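**One step.** In a one-step world of starting material and dissolved gas going to target, [target]/[starting material] ends at the equilibrium constant times [dissolved gas]; this flask also has crystals.

    gas phase ⇌ dissolved gas, rate k1*(csat - [dissolved gas]) (k1 = 0.25 s⁻¹, csat = 0.14 mM)
    starting material + dissolved gas ⇌ target (K2 = 3900 M⁻¹, k2 = 1000 M⁻¹ s⁻¹)
    crystals ⇌ target, rate k3*(cs3 - [target]) while solid is left; crystals form when [target] > cs3 (cs3 = 0.060 mM, k3 = 5.3 s⁻¹)

starting material 0.50 mM; gas phase 0.14 mM (held); time 80 s

- target is meant together with its crystals
- solid, in amounts per volume of the solution: crystals
- at the start none of the gas is dissolved
- run time (flask): 80 s

1. how much target and crystals together there is at 80 s, in percent of the starting material charged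
2. the change that raises the amount of target and crystals together at 80 s, in percent of the starting material charged most ("none" if none brings more than 2 percentage points) (oak / elm / alder / cedar / none)
3. amount of target and crystals together at 80 s, in percent of the starting material charged, after oak

- oak: doubling the dissolution coefficient of step 3, all else as stated
- elm: doubling the saturation concentration of gas phase, all else as stated
- alder: doubling the transfer coefficient of step 1, all else as stated
- cedar: doubling the solubility in step 3, all else as stated

**The floor.** If the flask reaches equilibrium with crystals left, [dissolved gas] stands at 0.14 mM and [target] at 0.060 mM. [starting material] then stands at the floor 0.110 mM, the solubility divided by the equilibrium constant times the saturation concentration. At the rate into an empty solution, the gas for conversion down to the floor takes about 11.1 s, and at saturation the forward step alone gives starting material a pseudo-first-order half-life of 4.95 s; both are shorter than the 80 s of the run, so the reckoning takes thermodynamic control and gives 78.0 %. Oak and alder do not enter the floor, so oak gives 78.0 %. Among the changes, the floor points to elm.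

**Lean neighbour.** The neighbour charged with 0.12 mM looks nearly the same, but at equilibrium with the gas at saturation, crystals need a charge above the floor plus the solubility, 0.170 mM. Because its charge is less than that, the reckoning puts no solid there, and the one-step law leaves 64.7 % of its charge as starting material.

**The forecast.** The forecast gives 78 %, elm as the best change and 78 % after oak, holding that “Changing the dissolution or transfer coefficient therefore does almost nothing”.

**The run.** The simulation gives 77.7 %, elm as the best change with a gain of 11 percentage points, and 77.7 % after oak. In the flask, the step from starting material + dissolved gas to target has half of its turnover up to the asked time done by 15.4 s, earlier than the 80 s of the run, and the answer has moved by 5 points at a time of 44.3 s. The neighbour charged with 0.12 mM, below the onset, holds crystals at 0 % and starting material at 64.7 % of its charge.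

Its constants are made up; no experiment stands behind them.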